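**Retrosynthetic overview**
- Target 24 comes from pentamethyl ether 22 by two O-demethylations: iodide dealkylation of the pyranone methyl ether (to 23), then BBr3 cleavage of the four aryl methyl ethers.
- The strategy rests on ring B: its benzophenone carbonyl carbon and the CH2 that leads to pyranone C6 sit on adjacent ring carbons, with ring oxygens ortho and para to the carbonyl-bearing carbon. Ring B is therefore introduced as 3,5-dimethoxybenzyne (from silyl triflate 16) inserted into the C(=O)–CH2 bond of the ring A aroylmethyl pyranone 8.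
- Ketone 8 comes from ring A aldehyde 4 and 4-methoxy-6-methyl-2-pyranone 5 by aldol addition and oxidation; 4 comes from divarinol 1, and 16 from 3,5-dimethoxyphenol 9.
- No ring is built: ring A, ring B and the pyranone are bought intact. Ring A and the pyranone are joined first, ring B is spliced between them in step 8, and the methyl ethers are removed last.

Key step: step 8

Remark: the target has no stereocentre; the carbinol carbon of 7 is the only stereocentre on the route, is formed racemic and is removed in step 4.

**Route**

Step 1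
Reactants: 1 5-propylresorcinol (divarinol)
Product: 2 1,3-dimethoxy-5-propylbenzene
Conditions: Me2SO4 (2.5 equiv), K2CO3 (3 equiv), acetone, reflux
Reagents that add atoms: dimethyl sulfate, COS(=O)(=O)OC
Why: Williamson-type O-methylation of both phenoxides by dimethyl sulfate under K2CO3 is a standard exhaustive methylation of a resorcinol and should leave the ring carbons untouched.

Step 2
Reactants: 2 1,3-dimethoxy-5-propylbenzene
Product: 4 2,4-dimethoxy-6-propylbenzaldehyde, via iminium chloride 3 (not isolated)
Conditions: POCl3 (1.3 equiv), DMF, 0 °C to 65 °C; then ice–water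
Reagents that add atoms: N,N-dimethylformamide, CN(C)C=O; water, O
Why: Vilsmeier–Haack formylation of a 5-alkylresorcinol dimethyl ether should occur mainly at the ring carbon para to one methoxy group and ortho to the other (next to the propyl chain) rather than at the more crowded carbon between the two methoxy groups, and hydrolysis of iminium salt 3 releases the aldehyde.

Step 3
Reactants: 4 2,4-dimethoxy-6-propylbenzaldehyde; 5 4-methoxy-6-methyl-2H-pyran-2-one
Product: 7 racemic 6-[2-(2,4-dimethoxy-6-propylphenyl)-2-hydroxyethyl]-4-methoxy-2H-pyran-2-one, via lithium dienolate 6 (not isolated)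
Conditions: 5 (1.2 equiv), LiN(i-Pr)2 (1.15 equiv), THF, −78 °C; then 4 (1.0 equiv), −78 °C; AcOH quench at −78 °C
Reagents that add atoms: none
Why: LiN(i-Pr)2 should deprotonate the C6 methyl group of 5 to the extended vinylogous-ester dienolate 6, which undergoes aldol addition through its exocyclic carbon to the non-enolisable aldehyde 4; the carbinol stereocentre is formed without control (racemate), which is immaterial because step 4 removes it.

Step 4
Reactants: 7 racemic 6-[2-(2,4-dimethoxy-6-propylphenyl)-2-hydroxyethyl]-4-methoxy-2H-pyran-2-one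
Product: 8 6-[2-(2,4-dimethoxy-6-propylphenyl)-2-oxoethyl]-4-methoxy-2H-pyran-2-one
Conditions: Dess–Martin periodinane (1.3 equiv), pyridine (3 equiv), CH2Cl2, 0 °C to rt
Reagents that add atoms: none
Why: Dess–Martin oxidation of a secondary benzylic alcohol to the aryl ketone under pyridine-buffered, non-acidic conditions should avoid dehydration of the beta-hydroxy compound to a styrylpyranone.

Step 5
Reactants: 9 3,5-dimethoxyphenol
Product: 10 3,5-dimethoxyphenyl N-isopropylcarbamate
Conditions: i-PrNCO (1.5 equiv), Et3N (0.2 equiv), CH2Cl2, rt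
Reagents that add atoms: isopropyl isocyanate, CC(C)N=C=O
Why: base-catalysed addition of the phenol to the isocyanate gives the N-monoalkyl carbamate, which serves as the directing group for the next step and can later be removed under mild base.

Step 6
Reactants: 10 3,5-dimethoxyphenyl N-isopropylcarbamate
Product: 14 3,5-dimethoxy-2-(trimethylsilyl)phenyl N-isopropylcarbamate, via N-silyl carbamate 11 (not isolated), via aryllithium 12 (not isolated), via bis-silyl carbamate 13 (not isolated)
Conditions: Me3SiOTf (1.1 equiv), TMEDA, Et2O, 0 °C to rt; n-BuLi (2.2 equiv), TMEDA, −78 °C; Me3SiCl, −78 °C to rt; dilute aqueous acid work-up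
Reagents that add atoms: chlorotrimethylsilane, C[Si](C)(C)Cl
Why: directed ortho-metalation in which, after in situ N-silylation to 11, the carbamate and the neighbouring methoxy group cooperatively direct n-BuLi to the ring carbon between them (C2 and C6 are equivalent by symmetry), aryllithium 12 is C-silylated to 13 and the labile N–Si bond is hydrolysed on work-up.

Step 7
Reactants: 14 3,5-dimethoxy-2-(trimethylsilyl)phenyl N-isopropylcarbamate
Product: 16 3,5-dimethoxy-2-(trimethylsilyl)phenyl trifluoromethanesulfonate, via silylphenoxide 15 (not isolated)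
Conditions: DBU (1.5 equiv), Et2NH (1.25 equiv), MeCN, 40 °C; then PhNTf2 (1.5 equiv), rt
Reagents that add atoms: N-phenylbis(trifluoromethanesulfonimide), O=S(=O)(N(c1ccccc1)S(=O)(=O)C(F)(F)F)C(F)(F)F
Why: DBU should induce E1cB cleavage of the N-monoalkyl carbamate (the isopropyl isocyanate released is scavenged by Et2NH as a urea), and phenoxide 15 is O-sulfonylated in the same flask by PhNTf2, a standard one-pot route to ortho-silylaryl triflates.

Step 8
Reactants: 8 6-[2-(2,4-dimethoxy-6-propylphenyl)-2-oxoethyl]-4-methoxy-2H-pyran-2-one; 16 3,5-dimethoxy-2-(trimethylsilyl)phenyl trifluoromethanesulfonate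
Product: 22 6-[2-(2,4-dimethoxy-6-propylbenzoyl)-3,5-dimethoxybenzyl]-4-methoxy-2H-pyran-2-one, via caesium enolate 17 (not isolated), via 3,5-dimethoxybenzyne 18 (not isolated), via aryl anion 19 (not isolated), via benzocyclobutenoxide 20 (not isolated), via benzylic anion 21 (not isolated)
Conditions: CsF (3 equiv), MeCN, 80 °C; 8 (1.25 equiv) in the flask, 16 (1.0 equiv) added over several hours
Reagents that add atoms: none
Why: Proposed new method: CsF desilylates 16 to 3,5-dimethoxybenzyne 18 and deprotonates the CH2 of 8 (acidified by the aryl ketone and by C6 of the 2-pyranone, a vinylogous ester) to enolate 17; C-attack of 17 at the aryne carbon meta to the C3 methoxy group gives aryl anion 19, which adds to the adjacent ring A ketone (4-exo-trig) to form the strained benzocyclobutenoxide 20, and retro-aldol-type scission of the old C(=O)–CH2 bond then gives the diaryl ketone and the pyranone-stabilised benzylic anion 21, which is protonated to 22. The closest known reaction type is the fluoride-triggered acyl-alkylation of arynes by beta-ketoesters, established for this same 3,5-dimethoxybenzyne; the new element is that the ester is replaced by its vinylog, a 4-methoxy-2-pyranon-6-yl group. No ring of the target is closed (the four-membered ring is transient and reopens) and no stereocentre is formed. The regioselectivity needed is attack at the aryne carbon remote from the C3 methoxy group, which that group should secure by inductive polarisation and distortion of the aryne, placing the developing negative charge next to oxygen so that the acyl group ends up between the methoxy group and the new CH2. The chemoselectivity needed is C-arylation rather than O-arylation or (4+2) addition of the aryne to the pyranone diene, which the soft doubly stabilised carbanion, the excess of 8 and the slow release of the aryne should favour; the crowded tetra-ortho-substituted benzophenone bond is made intramolecularly, which is what should make it accessible.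

Step 9
Reactants: 22 6-[2-(2,4-dimethoxy-6-propylbenzoyl)-3,5-dimethoxybenzyl]-4-methoxy-2H-pyran-2-one
Product: 23 6-[2-(2,4-dimethoxy-6-propylbenzoyl)-3,5-dimethoxybenzyl]-4-hydroxy-2H-pyran-2-one
Conditions: LiI (3–4 equiv), pyridine, 100 °C; then dilute aqueous HCl work-up
Reagents that add atoms: none
Why: SN2 dealkylation by iodide at the methyl group of the vinylogous ester is the same reaction type as LiI cleavage of methyl esters, the leaving group being the well-stabilised 4-pyranolate, whereas the aryl methyl ethers have much poorer phenoxide leaving groups and should survive at this temperature.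

Step 10
Reactants: 23 6-[2-(2,4-dimethoxy-6-propylbenzoyl)-3,5-dimethoxybenzyl]-4-hydroxy-2H-pyran-2-one
Product: 24 6-[2-(2,4-dihydroxy-6-propylbenzoyl)-3,5-dihydroxybenzyl]-4-hydroxy-2H-pyran-2-one (target CNP0306954.0)
Conditions: BBr3 (8–10 equiv), CH2Cl2, −78 °C to rt; ice–water quench
Reagents that add atoms: none
Why: BBr3 cleavage of aryl methyl ethers (complexation at oxygen, then bromide attack at methyl) is assisted by chelation for the two ethers ortho to the ketone, the 4-hydroxy-2-pyranone is carried through as its borate, and the cold-to-ambient regime should avoid acid-promoted condensation of the polyphenolic benzophenone.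

**Compound list**
1 | 5-propylresorcinol (divarinol) | CCCc1cc(O)cc(O)c1 | starting material
2 | 1,3-dimethoxy-5-propylbenzene | CCCc1cc(OC)cc(OC)c1 | intermediate
3 | N-[(2,4-dimethoxy-6-propylphenyl)methylidene]-N-methylmethanaminium chloride (iminium chloride) | CCCc1cc(OC)cc(OC)c1C=[N+](C)C.[Cl-] | intermediate (not isolated)
4 | 2,4-dimethoxy-6-propylbenzaldehyde | CCCc1cc(OC)cc(OC)c1C=O | intermediate
5 | 4-methoxy-6-methyl-2H-pyran-2-one | Cc1cc(OC)cc(=O)o1 | starting material
6 | lithium 4-methoxy-6-methylidene-6H-pyran-2-olate (lithium dienolate of 5) | C=C1C=C(OC)C=C(O[Li])O1 | intermediate (not isolated)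
7 | racemic 6-[2-(2,4-dimethoxy-6-propylphenyl)-2-hydroxyethyl]-4-methoxy-2H-pyran-2-one | CCCc1cc(OC)cc(OC)c1C(O)Cc1cc(OC)cc(=O)o1 | intermediate
8 | 6-[2-(2,4-dimethoxy-6-propylphenyl)-2-oxoethyl]-4-methoxy-2H-pyran-2-one | CCCc1cc(OC)cc(OC)c1C(=O)Cc1cc(OC)cc(=O)o1 | intermediate
9 | 3,5-dimethoxyphenol | COc1cc(O)cc(OC)c1 | starting material
10 | 3,5-dimethoxyphenyl N-isopropylcarbamate | COc1cc(OC)cc(OC(=O)NC(C)C)c1 | intermediate
11 | 3,5-dimethoxyphenyl N-isopropyl-N-(trimethylsilyl)carbamate (N-silyl carbamate) | COc1cc(OC)cc(OC(=O)N(C(C)C)[Si](C)(C)C)c1 | intermediate (not isolated)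
12 | 2-lithio-3,5-dimethoxyphenyl N-isopropyl-N-(trimethylsilyl)carbamate (aryllithium) | COc1cc(OC)c([Li])c(OC(=O)N(C(C)C)[Si](C)(C)C)c1 | intermediate (not isolated)
13 | 3,5-dimethoxy-2-(trimethylsilyl)phenyl N-isopropyl-N-(trimethylsilyl)carbamate (bis-silyl carbamate) | COc1cc(OC)c([Si](C)(C)C)c(OC(=O)N(C(C)C)[Si](C)(C)C)c1 | intermediate (not isolated)
14 | 3,5-dimethoxy-2-(trimethylsilyl)phenyl N-isopropylcarbamate | COc1cc(OC)c([Si](C)(C)C)c(OC(=O)NC(C)C)c1 | intermediate
15 | 3,5-dimethoxy-2-(trimethylsilyl)phenoxide, DBU-H salt (silylphenoxide) | COc1cc(OC)c([Si](C)(C)C)c([O-])c1.C1CCC2=[NH+]CCCN2CC1 | intermediate (not isolated)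
16 | 3,5-dimethoxy-2-(trimethylsilyl)phenyl trifluoromethanesulfonate | COc1cc(OC)c([Si](C)(C)C)c(OS(=O)(=O)C(F)(F)F)c1 | intermediate
17 | caesium enolate of 8 | CCCc1cc(OC)cc(OC)c1C([O-])=Cc1cc(OC)cc(=O)o1.[Cs+] | intermediate (not isolated)
18 | 3,5-dimethoxybenzyne (1,2-didehydro-3,5-dimethoxybenzene) | COC1=CC(OC)=CC#C1 | intermediate (not isolated)
19 | aryl anion from addition of 17 to 18 (caesium salt; carbanion between the new C–C bond and the methoxy group) | CCCc1cc(OC)cc(OC)c1C(=O)C(c1cc(OC)cc(=O)o1)c1cc(OC)cc(OC)[c-]1.[Cs+] | intermediate (not isolated)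
20 | benzocyclobutenoxide (caesium salt) bearing the ring A aryl group and the pyranonyl group on the four-membered ring | CCCc1cc(OC)cc(OC)c1C1([O-])C(c2cc(OC)cc(=O)o2)c2cc(OC)cc(OC)c21.[Cs+] | intermediate (not isolated)
21 | benzylic anion of 22 (caesium salt, delocalised into the pyranone) | CCCc1cc(OC)cc(OC)c1C(=O)c1c(OC)cc(OC)cc1[CH-]c1cc(OC)cc(=O)o1.[Cs+] | intermediate (not isolated)
22 | 6-[2-(2,4-dimethoxy-6-propylbenzoyl)-3,5-dimethoxybenzyl]-4-methoxy-2H-pyran-2-one | CCCc1cc(OC)cc(OC)c1C(=O)c1c(OC)cc(OC)cc1Cc1cc(OC)cc(=O)o1 | intermediate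
23 | 6-[2-(2,4-dimethoxy-6-propylbenzoyl)-3,5-dimethoxybenzyl]-4-hydroxy-2H-pyran-2-one | CCCc1cc(OC)cc(OC)c1C(=O)c1c(OC)cc(OC)cc1Cc1cc(O)cc(=O)o1 | intermediate
24 | 6-[2-(2,4-dihydroxy-6-propylbenzoyl)-3,5-dihydroxybenzyl]-4-hydroxy-2H-pyran-2-one (CNP0306954.0) | CCCc1cc(O)cc(O)c1C(=O)c1c(O)cc(O)cc1Cc1cc(O)cc(=O)o1 | target

**Step count**
Total: 10 steps. Longest linear sequence: 7 steps (steps 1, 2, 3, 4, 8, 9, 10 from divarinol); the ring B branch (steps 5–7) is convergent.

**Steps most likely to fail, with fallbacks**

Step 8 (new method). The aryne may be consumed by (4+2) addition to the pyranone diene or by O-arylation of the enolate. Alternatively, the 4-exo closure onto the hindered ring A ketone may be too slow, so that the aryl anion is simply protonated and only alpha-arylation results. The fallback uses known chemistry, sets out from aldehyde 4 and silyl triflate 16, and comes back to the route at 23. Aldol addition of LiCH2CO2Et (from EtOAc and LiN(i-Pr)2, THF, −78 °C) to 4 should give ethyl 3-(2,4-dimethoxy-6-propylphenyl)-3-hydroxypropanoate F1. Dess–Martin oxidation should give the beta-ketoester ethyl 3-(2,4-dimethoxy-6-propylphenyl)-3-oxopropanoate F2. The established aryne acyl-alkylation of this beta-ketoester with 16 (CsF, MeCN, 80 °C) should give ethyl 2-[2-(2,4-dimethoxy-6-propylbenzoyl)-3,5-dimethoxyphenyl]acetate F3. Saponification with LiOH in THF–water gives 2-[2-(2,4-dimethoxy-6-propylbenzoyl)-3,5-dimethoxyphenyl]acetic acid F4, which 1,1'-carbonyldiimidazole converts into the acyl imidazolide F5. C-acylation of the lithium dienolate of 2,2,6-trimethyl-4H-1,3-dioxin-4-one (excess, THF, −78 °C) with F5 gives 6-{3-[2-(2,4-dimethoxy-6-propylbenzoyl)-3,5-dimethoxyphenyl]-2-oxopropyl}-2,2-dimethyl-4H-1,3-dioxin-4-one F6. Heating F6 in toluene at 110 °C expels acetone to give the acylketene F7, which cyclises through its ketone enol oxygen to the 4-hydroxy-2-pyranone 23. This bypasses step 9; step 10 then completes the synthesis.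

Step 3. Addition of the dienolate to the hindered, electron-rich aldehyde may be reversible (retro-aldol on warming), deprotonation at C3 of the pyranone may compete with the C6 methyl group, and the adduct may dehydrate to the styrylpyranone. The fallback sets out from 4 and comes back at 8, replacing steps 3 and 4 by an acylation. Pinnick oxidation of 4 (NaClO2, NaH2PO4, 2-methyl-2-butene, t-BuOH–water) should give 2,4-dimethoxy-6-propylbenzoic acid F8. Oxalyl chloride with catalytic DMF converts it into 2,4-dimethoxy-6-propylbenzoyl chloride F9. Claisen-type C-acylation of dienolate 6 (2 equiv, since the product is deprotonated by the second equivalent) with F9 in THF at −78 °C, followed by acidic work-up, should give ketone 8 directly.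

Step 9. Dealkylation of the vinylogous ester may be slow at a temperature that spares the aryl ethers, or the chelated methoxy groups ortho to the ketone may be cleaved concurrently and give mixtures of partly demethylated material. The fallback sets out from 22 and comes back at 24. The separate iodide stage is dropped and 22 is treated with excess BBr3 in CH2Cl2 (−78 °C to rt, extended time). This cleaves the pyranone methyl ether by the Lewis-acid pathway (boron bound at the lactone carbonyl, bromide attack at methyl, as for methyl esters) together with the four aryl ethers in one flask. No new isolated compound arises.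

**Further compounds**
F1 | step 8 | ethyl 3-(2,4-dimethoxy-6-propylphenyl)-3-hydroxypropanoate (racemic) | CCCc1cc(OC)cc(OC)c1C(O)CC(=O)OCC
F2 | step 8 | ethyl 3-(2,4-dimethoxy-6-propylphenyl)-3-oxopropanoate | CCCc1cc(OC)cc(OC)c1C(=O)CC(=O)OCC
F3 | step 8 | ethyl 2-[2-(2,4-dimethoxy-6-propylbenzoyl)-3,5-dimethoxyphenyl]acetate | CCCc1cc(OC)cc(OC)c1C(=O)c1c(OC)cc(OC)cc1CC(=O)OCC
F4 | step 8 | 2-[2-(2,4-dimethoxy-6-propylbenzoyl)-3,5-dimethoxyphenyl]acetic acid | CCCc1cc(OC)cc(OC)c1C(=O)c1c(OC)cc(OC)cc1CC(=O)O
F5 | step 8 | 1-{2-[2-(2,4-dimethoxy-6-propylbenzoyl)-3,5-dimethoxyphenyl]acetyl}imidazole (acyl imidazolide) | CCCc1cc(OC)cc(OC)c1C(=O)c1c(OC)cc(OC)cc1CC(=O)n1ccnc1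
F6 | step 8 | 6-{3-[2-(2,4-dimethoxy-6-propylbenzoyl)-3,5-dimethoxyphenyl]-2-oxopropyl}-2,2-dimethyl-4H-1,3-dioxin-4-one | CCCc1cc(OC)cc(OC)c1C(=O)c1c(OC)cc(OC)cc1CC(=O)CC1=CC(=O)OC(C)(C)O1
F7 | step 8 | 6-[2-(2,4-dimethoxy-6-propylbenzoyl)-3,5-dimethoxyphenyl]-3,5-dioxohexanoyl ketene (acylketene) | CCCc1cc(OC)cc(OC)c1C(=O)c1c(OC)cc(OC)cc1CC(=O)CC(=O)C=C=O
F8 | step 3 | 2,4-dimethoxy-6-propylbenzoic acid | CCCc1cc(OC)cc(OC)c1C(=O)O
F9 | step 3 | 2,4-dimethoxy-6-propylbenzoyl chloride | CCCc1cc(OC)cc(OC)c1C(=O)Cl
F0 | step 9 | none | none
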